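**Retrosynthetic overview**

1. Target ⇒ a seco-calyxin p-hydroxystyrene (helichrysetin carrying an open (3R,5S)-diarylheptenol chain at C3′) plus the vinylogous p-quinone methide of a (5S)-diarylheptenediol. In one flask the C3–C1″ bond forms first, then the O1–C2 bond; this is the only ring-forming event.
2. Seco-calyxin ⇒ helichrysetin plus the same diarylheptenediol, by dehydrative Friedel–Crafts allylation at C3′ through the free allyl cation (no ring formed).
3. Diarylheptenediol ⇒ (S)-homoallylic alcohol plus a racemic aryl vinyl carbinol (cross-metathesis). The homoallylic alcohol comes from 3-(4-hydroxyphenyl)propanal by catalytic asymmetric allylboration, which supplies both remote carbinol centres of the target.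
4. Helichrysetin ⇒ 2′,4′-dihydroxy-6′-methoxyacetophenone plus 4-hydroxybenzaldehyde (Claisen–Schmidt). No protecting groups are used anywhere.
5. Ring order: all benzene rings are bought; the oxane is the only ring made and it is made last, with C2, C3 and the exocyclic centre set in that step.

Assumption: the presumed biosynthesis is taken to be the non-enzymatic union of helichrysetin with two p-hydroxycinnamyl-cation/quinone-methide equivalents of a (5S)-1,7-bis(4-hydroxyphenyl)heptenediol, the second union closing the oxane by oxa-Michael addition.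

**Route**

Step 1
Reactants: 1 3-(4-hydroxyphenyl)propanal; 2 allylboronic acid pinacol ester
Product: 4 4-[(3S)-3-hydroxyhex-5-en-1-yl]phenol, via O-pinacolboryl ether 3 (not isolated)
Conditions: (R)-3,3′-bis(2,4,6-triisopropylphenyl)-1,1′-binaphthyl-2,2′-diyl hydrogen phosphate (5 mol%), toluene/CH2Cl2, −30 °C; then aq. NaHCO3
Reagents that add atoms: none
Why: Chiral-phosphoric-acid-catalysed asymmetric allylboration (Antilla type), in which the acid organises a closed chair transition state and delivers allyl to the Re face of the unbranched aldehyde to set the (S)-carbinol (about 90% ee expected, the free phenol being inert to the pinacol boronate), and because two such units are joined later the minor enantiomer ends up in separable diastereomers.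

Step 2
Reactants: 5 4-hydroxybenzaldehyde; 6 vinylmagnesium bromide
Product: 7 rac-4-(1-hydroxyprop-2-en-1-yl)phenol
Conditions: CH2=CHMgBr (2.5 equiv), THF, 0 °C to rt; then H2O (pH 7 buffer)
Reagents that add atoms: none
Why: Grignard 1,2-addition in which the first equivalent deprotonates the phenol and the second adds to the aldehyde of the resulting phenoxide ArOMgBr; the new carbinol centre is left racemic on purpose because it is erased when this alcohol is later ionised.

Step 3
Reactants: 4 4-[(3S)-3-hydroxyhex-5-en-1-yl]phenol; 7 rac-4-(1-hydroxyprop-2-en-1-yl)phenol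
Product: 8 (2E,5S)-1,7-bis(4-hydroxyphenyl)hept-2-ene-1,5-diol (1:1 at C1)
Conditions: second-generation Hoveyda–Grubbs catalyst RuCl2(H2IMes)(=CH-C6H4-2-OiPr) (5 mol%), 1,4-benzoquinone (10 mol%), CH2Cl2/EtOAc, 40 °C; 7 in threefold excess
Reagents that add atoms: none
Why: Olefin cross-metathesis of a terminal homoallylic olefin with a secondary allylic alcohol (a slow homodimeriser, used in excess) gives the E-disubstituted olefin under thermodynamic control, tolerates free phenols and alcohols, is protected against hydride-induced olefin migration by the benzoquinone, and does not touch the C5 stereocentre.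

Step 4
Reactants: 9 1-(2,4-dihydroxy-6-methoxyphenyl)ethan-1-one; 5 4-hydroxybenzaldehyde
Product: 10 helichrysetin
Conditions: BF3·OEt2 (3 equiv), 1,4-dioxane, rt; then H2O/MeOH, 40 °C
Reagents that add atoms: none
Why: Claisen–Schmidt condensation under BF3 promotion, in which the difluoroboron chelate of the ortho-hydroxy ketone is the enol partner, which works on unprotected phenols, gives only the E-enone and avoids the base-induced chalcone-to-flavanone cyclisation; no stereocentre is formed.

Step 5
Reactants: 10 helichrysetin; 8 (2E,5S)-1,7-bis(4-hydroxyphenyl)hept-2-ene-1,5-diol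
Product: 12 3′-[(1E,3R,5S)-5-hydroxy-1,7-bis(4-hydroxyphenyl)hept-1-en-3-yl]helichrysetin, via p-hydroxycinnamyl-type cation 11 (not isolated)
Conditions: p-TsOH·H2O (5 mol%), MeCN, 0 °C to rt; 10 (3 equiv), 8 added over 2 h
Reagents that add atoms: none
Why: Dehydrative Friedel–Crafts (SN1) allylation in which the sulfonic acid ionises the benzylic-allylic carbinol of 8 to the allyl cation 11 (kept O-protonated as its tosylate ion pair by this strong acid, so that addition is reversible), which the acylphloroglucinol ring of 10 captures at C3′ (between the two hydroxyls, the C5′ site being screened by the in-plane O-methyl group) and at the allyl terminus remote from the aryl group so that styrene conjugation is kept (benzylic C- and O-adducts re-ionise and funnel to this isomer), while the new C3 centre is set anti to the C5 hydroxyl by attack opposite the C4–C5 bond in the conformer whose hydroxyl oxygen leans over the cation, a 1,3-induction expected to be only moderate so that the syn epimer is removed by chromatography and excess 10 is recovered.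

Step 6
Reactants: 12 3′-[(1E,3R,5S)-5-hydroxy-1,7-bis(4-hydroxyphenyl)hept-1-en-3-yl]helichrysetin; 8 (2E,5S)-1,7-bis(4-hydroxyphenyl)hept-2-ene-1,5-diol
Product: 15 target, via vinylogous quinone methide 13 (not isolated), via ring-open quinone methide 14 (not isolated)
Conditions: (PhO)2P(O)OH (10 mol%), CH2Cl2/MeCN (4:1), 0 °C; 8 (1.5 equiv) added over 6 h
Reagents that add atoms: none
Why: Proposed new method: diphenyl phosphate, too weak an acid to hold the electrophile as a cation, dehydrates 8 to the hydrogen-bonded neutral quinone methide 13, whose benzylic methide carbon (the 1,6-site, as in known phosphoric-acid-catalysed 1,6-additions to alkenyl-substituted p-quinone methides made in situ from p-hydroxybenzyl alcohols, and here kinetic and irreversible, unlike the reversible cationic regime of step 5) is attacked by the β-carbon of the p-hydroxystyrene of 12, a vinylogous phenol and the most nucleophilic π-site left in 12, to give quinone methide 14, which its C5 hydroxyl closes at once by intramolecular oxa-1,6-addition (the step that makes calyxin-type oxanes); the net anti addition across the E-styrene through a chair with the C4 aryl group and the C6 side chain equatorial sets C3 (R) and C2 (S) all-equatorial (C2 can also equilibrate by reversible ring opening), and the exocyclic (S) centre comes from an open antiperiplanar transition state in which the two quinoid aryl groups are anti and the methide hydrogen, not the alkenyl arm, lies next to the branched C3 substituent; the closest known reaction types are acid-catalysed additions of electron-rich styrenes and phenols to p-quinone methides and cation–olefin cyclisations terminated by a hydroxyl group.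

**Compound list**

1 | 3-(4-hydroxyphenyl)propanal | O=CCCc1ccc(O)cc1 | starting material
2 | allylboronic acid pinacol ester (2-allyl-4,4,5,5-tetramethyl-1,3,2-dioxaborolane) | C=CCB1OC(C)(C)C(C)(C)O1 | starting material
3 | 2-{[(3S)-1-(4-hydroxyphenyl)hex-5-en-3-yl]oxy}-4,4,5,5-tetramethyl-1,3,2-dioxaborolane | C=CC[C@@H](OB1OC(C)(C)C(C)(C)O1)CCc1ccc(O)cc1 | intermediate (not isolated)
4 | 4-[(3S)-3-hydroxyhex-5-en-1-yl]phenol | C=CC[C@@H](O)CCc1ccc(O)cc1 | intermediate
5 | 4-hydroxybenzaldehyde | O=Cc1ccc(O)cc1 | starting material
6 | vinylmagnesium bromide | C=C[Mg]Br | starting material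
7 | rac-4-(1-hydroxyprop-2-en-1-yl)phenol | C=CC(O)c1ccc(O)cc1 | intermediate
8 | (2E,5S)-1,7-bis(4-hydroxyphenyl)hept-2-ene-1,5-diol, 1:1 mixture of C1 epimers | OC(/C=C/C[C@@H](O)CCc1ccc(O)cc1)c1ccc(O)cc1 | intermediate
9 | 1-(2,4-dihydroxy-6-methoxyphenyl)ethan-1-one | COc1cc(O)cc(O)c1C(C)=O | starting material
10 | helichrysetin, (E)-1-(2,4-dihydroxy-6-methoxyphenyl)-3-(4-hydroxyphenyl)prop-2-en-1-one | COc1cc(O)cc(O)c1C(=O)/C=C/c1ccc(O)cc1 | intermediate
11 | (2E,5S)-5-hydroxy-1,7-bis(4-hydroxyphenyl)hept-2-en-1-ylium, the p-hydroxycinnamyl-type allyl cation from 8 (counter-ion p-toluenesulfonate) | Oc1ccc([CH+]/C=C/C[C@@H](O)CCc2ccc(O)cc2)cc1 | intermediate (not isolated)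
12 | (E)-1-{2,4-dihydroxy-3-[(1E,3R,5S)-5-hydroxy-1,7-bis(4-hydroxyphenyl)hept-1-en-3-yl]-6-methoxyphenyl}-3-(4-hydroxyphenyl)prop-2-en-1-one | COc1cc(O)c([C@@H](/C=C/c2ccc(O)cc2)C[C@@H](O)CCc2ccc(O)cc2)c(O)c1C(=O)/C=C/c1ccc(O)cc1 | intermediate
13 | 4-[(2E,5S)-5-hydroxy-7-(4-hydroxyphenyl)hept-2-en-1-ylidene]cyclohexa-2,5-dien-1-one | O=C1C=CC(=C/C=C/C[C@@H](O)CCc2ccc(O)cc2)C=C1 | intermediate (not isolated)
14 | ring-open p-quinone methide from 12 and 13: the target with the O1–C2 bond not yet formed, C2 being the sp2 methide carbon of a cyclohexa-2,5-dienone and the C6 hydroxyl free (oxane numbering: C3 R, C4 R, C6 S, C1″ S, C5″ S) | COc1cc(O)c([C@@H]([C@@H](C=C2C=CC(=O)C=C2)[C@H](/C=C/C[C@@H](O)CCc2ccc(O)cc2)c2ccc(O)cc2)C[C@H](CCc2ccc(O)cc2)O)c(O)c1C(=O)/C=C/c1ccc(O)cc1 | intermediate (not isolated)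
15 | (E)-1-{2,4-dihydroxy-3-[(2S,3R,4R,6S)-3-[(1S,2E,5S)-5-hydroxy-1,7-bis(4-hydroxyphenyl)hept-2-en-1-yl]-2-(4-hydroxyphenyl)-6-[2-(4-hydroxyphenyl)ethyl]oxan-4-yl]-6-methoxyphenyl}-3-(4-hydroxyphenyl)prop-2-en-1-one | COc1cc(O)c([C@@H]2C[C@H](CCc3ccc(O)cc3)O[C@H](c3ccc(O)cc3)[C@H]2[C@H](/C=C/C[C@@H](O)CCc2ccc(O)cc2)c2ccc(O)cc2)c(O)c1C(=O)/C=C/c1ccc(O)cc1 | target

**Step count**

Total: 6 steps. Longest linear sequence: 4 steps (1 → 4 → 8 → 12 → 15, that is steps 1, 3, 5 and 6).

**Steps most likely to fail, with fallbacks**

Step 6 (the union and ring closure). The risks are attack at the remote (1,8) terminus of 13, competing alkylation of the free C5′ position of the chalcone ring, and weak control of the exocyclic centre. The fallback sets out from 12 (with 5 and 4) and comes back at 15. The electrophile is changed to one that reacts at the benzylic carbon (its alkyne terminus is unsubstituted, so remote attack to an allene is disfavoured), and the heptenol arm is completed afterwards. 5 and HC≡CMgBr give rac-4-(1-hydroxyprop-2-yn-1-yl)phenol F1. 12 and F1 under the same phosphoric acid give, by propargylic substitution at the benzylic carbon followed by the same oxa-cyclisation, the ethynyl oxane F2. Semihydrogenation over Pd/CaCO3 poisoned with Pb(OAc)2 and quinoline gives the vinyl oxane F3. Cross-metathesis of F3 with 4 (second-generation Hoveyda–Grubbs catalyst RuCl2(H2IMes)(=CH-C6H4-2-OiPr)) installs the E-alkene together with the (5S)-carbinol and returns to the route at 15.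

Step 5 (Friedel–Crafts allylation). The risks are low 3,5-anti selectivity at the new C3 centre and partial reaction at C5′. The fallback sets out from 8 (with 10) and comes back at 12. Substitution through a free cation is replaced by a stereospecific metal-catalysed allylic substitution. 8 is cyclodehydrated (pyridinium p-toluenesulfonate, CH2Cl2) to the thermodynamically preferred cis-dihydropyran F4. Zerovalent palladium (Pd(PPh3)4, THF, 40 °C) ionises its benzylic-allylic C–O bond with inversion, and 10 attacks through C3′ at the allyl terminus remote from the aryl group, again with inversion. The net retention places the aryl group on the face the ring oxygen left, which turns the cis relationship of F4 into the (3R,5S) adduct 12, where the route is rejoined.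

Step 3 (cross-metathesis). The risks are isomerisation or ionisation of the p-hydroxybenzylic allylic alcohol 7 and of the product 8 on the metathesis catalyst. The fallback sets out from 1 (with 5) and comes back at 8. The alkene is made from an alkyne instead of by metathesis. 1 is propargylated with allenylboronic acid pinacol ester under the chiral phosphoric acid of step 1 to give 4-[(3S)-3-hydroxyhex-5-yn-1-yl]phenol F5. Its trilithio derivative (n-BuLi, THF, −78 °C) adds to the phenoxide ArOLi of 5 to give the ynediol (5S)-1,7-bis(4-hydroxyphenyl)hept-2-yne-1,5-diol F6. Hydroxyl-directed trans-hydroalumination with NaAlH2(OCH2CH2OMe)2 then gives the E-alkene and returns to the route at 8.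

**Further compounds**

F1 | step 6 | rac-4-(1-hydroxyprop-2-yn-1-yl)phenol | C#CC(O)c1ccc(O)cc1
F2 | step 6 | (E)-1-{2,4-dihydroxy-3-[(2S,3R,4R,6S)-2-(4-hydroxyphenyl)-6-[2-(4-hydroxyphenyl)ethyl]-3-[(1R)-1-(4-hydroxyphenyl)prop-2-yn-1-yl]oxan-4-yl]-6-methoxyphenyl}-3-(4-hydroxyphenyl)prop-2-en-1-one | COc1cc(O)c([C@@H]2C[C@H](CCc3ccc(O)cc3)O[C@H](c3ccc(O)cc3)[C@H]2[C@H](C#C)c2ccc(O)cc2)c(O)c1C(=O)/C=C/c1ccc(O)cc1
F3 | step 6 | (E)-1-{2,4-dihydroxy-3-[(2S,3R,4R,6S)-2-(4-hydroxyphenyl)-6-[2-(4-hydroxyphenyl)ethyl]-3-[(1S)-1-(4-hydroxyphenyl)prop-2-en-1-yl]oxan-4-yl]-6-methoxyphenyl}-3-(4-hydroxyphenyl)prop-2-en-1-one | COc1cc(O)c([C@@H]2C[C@H](CCc3ccc(O)cc3)O[C@H](c3ccc(O)cc3)[C@H]2[C@H](C=C)c2ccc(O)cc2)c(O)c1C(=O)/C=C/c1ccc(O)cc1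
F4 | step 5 | 4-[(2S,6S)-6-[2-(4-hydroxyphenyl)ethyl]-5,6-dihydro-2H-pyran-2-yl]phenol (2,6-cis) | O1[C@H](c2ccc(O)cc2)C=CC[C@@H]1CCc1ccc(O)cc1
F5 | step 3 | 4-[(3S)-3-hydroxyhex-5-yn-1-yl]phenol | C#CC[C@@H](O)CCc1ccc(O)cc1
F6 | step 3 | (5S)-1,7-bis(4-hydroxyphenyl)hept-2-yne-1,5-diol, 1:1 mixture of C1 epimers | OC(C#CC[C@@H](O)CCc1ccc(O)cc1)c1ccc(O)cc1
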